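Ring B is disconnected across C1'–C6' and C2'–C3'. C3'(OH), C4'(OMe), C5'(OMe) and C6' are the intact 3,4-dimethoxyfuran, whose ring oxygen becomes the 3'-hydroxyl, while C1' and C2' are the two carbons of an ethynyl group on C2 of the pyranone (ring C). One operation, a furan–alkyne Diels–Alder reaction followed by acid-triggered opening of the oxygen bridge, therefore closes and aromatizes ring B and sets its hydroxyl/methoxyl pattern without any differentiation of phenols. The dienophile is 5,7-bis(benzyloxy)-2-ethynyl-6,8-dimethoxychromen-4-one, with ring A fully oxygenated from a pentaoxygenated benzene and benzyl ethers on O5 and O7 that are removed by hydrogenolysis at the end.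

Key step: step 7

Remarks and assumptions on the chemistry:
- The 6- and 8-methoxyls must already be in the ring A building block; a phloroglucinol-type acetophenone such as 2,4,6-trihydroxyacetophenone would give a chromone lacking both. Ring A is therefore grown from 1,2,4,5-tetramethoxybenzene, whose four oxygens become O1, O8, O6 and O5; the fifth oxygen (O7) is added in step 1.
- The alkyne is made from the chromone-2-carbaldehyde without organolithium base, which would attack the C4 carbonyl.
- Assumption: 1,2,4,5-tetramethoxybenzene, ethyl diethoxyacetate, 3,4-dimethoxyfuran and (for one fallback) 3-(benzyloxy)-4,5-dimethoxybenzaldehyde are taken as catalogue compounds.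
- Primed locants refer to ring B; unprimed chromone locants to rings A and C.

Step 1
Reactants: 1 1,2,4,5-tetramethoxybenzene
Product: 4 2,3,5,6-tetramethoxyphenol, via aryllithium 2 (not isolated), via dimethyl arylboronate 3 (not isolated)
Conditions: n-BuLi, TMEDA, THF, 0 °C → rt; B(OMe)3, −78 °C → rt; 30% H2O2, AcOH, 0 °C → rt
Reagents that add atoms: hydrogen peroxide, OO
Why: Directed ortho-metalation removes the ring hydrogen flanked by two methoxyls, and borylation–oxidation of the aryllithium should install the fifth ring oxygen (the later O7) as a free phenol.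

Step 2
Reactants: 4 2,3,5,6-tetramethoxyphenol
Product: 6 1-(2,4-dihydroxy-3,5,6-trimethoxyphenyl)ethan-1-one, via tetramethoxy ketone 5 (not isolated)
Conditions: AcCl, AlCl3 (3.5 equiv), CH2Cl2, 0 °C → 40 °C; 1 M HCl
Reagents that add atoms: acetyl chloride, CC(=O)Cl
Why: Friedel–Crafts acylation at the only free ring position (para to the hydroxyl) should be followed in the same flask by aluminium-chelate-assisted cleavage of one methoxyl ortho to the new carbonyl; any material that keeps or loses both ortho methoxyls converges in step 3.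

Step 3
Reactants: 6 1-(2,4-dihydroxy-3,5,6-trimethoxyphenyl)ethan-1-one
Product: 7 1-(2,4,6-trihydroxy-3,5-dimethoxyphenyl)ethan-1-one
Conditions: AlCl3 (4 equiv), MeCN, 60 °C; 2 M HCl
Reagents that add atoms: none
Why: Chelation-controlled aryl methyl ether cleavage: carbonyl-bound aluminium activates only the remaining ortho methoxyl (C6), whereas the 3- and 5-methoxyls cannot form the six-membered chelate and should be retained.

Step 4
Reactants: 7 1-(2,4,6-trihydroxy-3,5-dimethoxyphenyl)ethan-1-one
Product: 8 1-[4,6-bis(benzyloxy)-2-hydroxy-3,5-dimethoxyphenyl]ethan-1-one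
Conditions: BnBr (2.1 equiv), K2CO3, DMF, rt, under argon
Reagents that add atoms: benzyl bromide, BrCc1ccccc1
Why: Williamson etherification should take the para hydroxyl and one ortho hydroxyl, because the last ortho hydroxyl is hydrogen-bonded to the acetyl carbonyl and much less nucleophilic, and no ring carbon is free for C-benzylation.

Step 5
Reactants: 8 1-[4,6-bis(benzyloxy)-2-hydroxy-3,5-dimethoxyphenyl]ethan-1-one; 9 ethyl diethoxyacetate
Product: 12 5,7-bis(benzyloxy)-6,8-dimethoxy-4-oxo-4H-chromene-2-carbaldehyde, via diethoxy diketone 10 (not isolated), via chromone acetal 11 (not isolated)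
Conditions: LiN(SiMe3)2 (3.3 equiv), THF, −78 °C → rt; then 2 M HCl, THF, 60 °C
Reagents that add atoms: water, O
Why: Crossed Claisen condensation of the ketone enolate with ester 9 (a poor enolate precursor), acid-catalysed cyclodehydration of the 2-hydroxyaryl 1,3-diketone to the 4-pyranone and hydrolysis of the acetal should give the aldehyde in one flask.

Step 6
Reactants: 12 5,7-bis(benzyloxy)-6,8-dimethoxy-4-oxo-4H-chromene-2-carbaldehyde
Product: 13 5,7-bis(benzyloxy)-2-ethynyl-6,8-dimethoxy-4H-chromen-4-one
Conditions: dimethyl (1-diazo-2-oxopropyl)phosphonate, K2CO3, MeOH/THF, 0 °C → rt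
Reagents that add atoms: dimethyl (1-diazo-2-oxopropyl)phosphonate, COP(=O)(OC)C(=[N+]=[N-])C(C)=O
Why: Seyferth–Gilbert homologation in its Ohira–Bestmann form should convert the non-enolizable aldehyde into the terminal alkyne under carbonate/methanol, which the vinylogous-ester C4 carbonyl tolerates.

Step 7
Reactants: 13 5,7-bis(benzyloxy)-2-ethynyl-6,8-dimethoxy-4H-chromen-4-one; 14 3,4-dimethoxyfuran
Product: 16 5,7-bis(benzyloxy)-2-(3-hydroxy-4,5-dimethoxyphenyl)-6,8-dimethoxy-4H-chromen-4-one, via oxanorbornadiene 15 (not isolated)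
Conditions: 14 (4 equiv), PhMe, 100 °C, sealed tube; then BF3·OEt2 (0.5 equiv), CH2Cl2, −40 → 0 °C
Reagents that add atoms: none
Why: The electron-rich diene 14 and the alkyne of 13, activated as a vinylogous ynone through C2=C3 and the C4 carbonyl, should combine in a concerted, asynchronous (4+2) cycloaddition that forms C1'–C6' and C2'–C3' and gives oxanorbornadiene 15; BF3 then ionizes the C6'–O bridge bond to a cation delocalized over C6', C2' and C4' (an oxocarbenium through the 4'-methoxyl), and loss of the C3' proton, directly or after a 1,2-hydride shift and enolization, gives the phenol with the former furan oxygen as the 3'-hydroxyl. The closest known reaction type is the Diels–Alder addition of furans, including 3,4-dialkoxyfurans, to activated alkynes followed by acid-catalysed isomerization of the 7-oxanorbornadienes to phenols. Ring B is closed by intermolecular cycloaddition, both sigma bonds being made in one event, and becomes aromatic by cleavage of the one-atom oxygen bridge, not by oxidation. No stereocenter survives, since the two bridgehead centers of racemic 15 are erased on aromatization. Two selectivities are needed: addition to the unhindered terminal alkyne and not to the C2=C3 bond, which is a trisubstituted enol-ether double bond deactivated by O1; and bridge opening at C6', not C3', secured because ionization at C3' would put positive charge on C1', the carbon carrying the electron-poor, BF3-complexed chromonyl group, while the symmetry of the furan makes the orientation of the cycloaddition irrelevant. Heating without acid first avoids Friedel–Crafts-type conjugate addition of the furan alpha carbon to the alkyne.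

Step 8
Reactants: 16 5,7-bis(benzyloxy)-2-(3-hydroxy-4,5-dimethoxyphenyl)-6,8-dimethoxy-4H-chromen-4-one
Product: 17 scaposin
Conditions: H2 (1 atm), Pd/C, EtOAc/MeOH, rt
Reagents that add atoms: none
Why: Hydrogenolysis of the two O-benzyl ethers should free the 5- and 7-hydroxyls, while aryl methyl ethers, the phenol and the chromone C2=C3 bond are inert under these conditions.

Compound list
1 | 1,2,4,5-tetramethoxybenzene | COc1cc(OC)c(OC)cc1OC | starting material
2 | (2,3,5,6-tetramethoxyphenyl)lithium | [Li]c1c(OC)c(OC)cc(OC)c1OC | intermediate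
3 | dimethyl (2,3,5,6-tetramethoxyphenyl)boronate | COB(OC)c1c(OC)c(OC)cc(OC)c1OC | intermediate
4 | 2,3,5,6-tetramethoxyphenol | COc1cc(OC)c(OC)c(O)c1OC | intermediate
5 | 1-(4-hydroxy-2,3,5,6-tetramethoxyphenyl)ethan-1-one | CC(=O)c1c(OC)c(OC)c(O)c(OC)c1OC | intermediate
6 | 1-(2,4-dihydroxy-3,5,6-trimethoxyphenyl)ethan-1-one | CC(=O)c1c(O)c(OC)c(O)c(OC)c1OC | intermediate
7 | 1-(2,4,6-trihydroxy-3,5-dimethoxyphenyl)ethan-1-one | CC(=O)c1c(O)c(OC)c(O)c(OC)c1O | intermediate
8 | 1-[4,6-bis(benzyloxy)-2-hydroxy-3,5-dimethoxyphenyl]ethan-1-one | CC(=O)c1c(O)c(OC)c(OCc2ccccc2)c(OC)c1OCc1ccccc1 | intermediate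
9 | ethyl diethoxyacetate | CCOC(=O)C(OCC)OCC | starting material
10 | 1-[4,6-bis(benzyloxy)-2-hydroxy-3,5-dimethoxyphenyl]-4,4-diethoxybutane-1,3-dione | CCOC(OCC)C(=O)CC(=O)c1c(O)c(OC)c(OCc2ccccc2)c(OC)c1OCc1ccccc1 | intermediate
11 | 5,7-bis(benzyloxy)-2-(diethoxymethyl)-6,8-dimethoxy-4H-chromen-4-one | CCOC(OCC)c1cc(=O)c2c(OCc3ccccc3)c(OC)c(OCc3ccccc3)c(OC)c2o1 | intermediate
12 | 5,7-bis(benzyloxy)-6,8-dimethoxy-4-oxo-4H-chromene-2-carbaldehyde | O=Cc1cc(=O)c2c(OCc3ccccc3)c(OC)c(OCc3ccccc3)c(OC)c2o1 | intermediate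
13 | 5,7-bis(benzyloxy)-2-ethynyl-6,8-dimethoxy-4H-chromen-4-one | C#Cc1cc(=O)c2c(OCc3ccccc3)c(OC)c(OCc3ccccc3)c(OC)c2o1 | intermediate
14 | 3,4-dimethoxyfuran | COc1cocc1OC | starting material
15 | 5,7-bis(benzyloxy)-2-(5,6-dimethoxy-7-oxabicyclo[2.2.1]hepta-2,5-dien-2-yl)-6,8-dimethoxy-4H-chromen-4-one (racemic, one enantiomer drawn; bridgeheads necessarily cis-bridged) | COC1=C(OC)[C@@H]2O[C@H]1C=C2c1cc(=O)c2c(OCc3ccccc3)c(OC)c(OCc3ccccc3)c(OC)c2o1 | intermediate
16 | 5,7-bis(benzyloxy)-2-(3-hydroxy-4,5-dimethoxyphenyl)-6,8-dimethoxy-4H-chromen-4-one (5,7-di-O-benzylscaposin) | COc1cc(-c2cc(=O)c3c(OCc4ccccc4)c(OC)c(OCc4ccccc4)c(OC)c3o2)cc(O)c1OC | intermediate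
17 | scaposin, 5,7-dihydroxy-2-(3-hydroxy-4,5-dimethoxyphenyl)-6,8-dimethoxy-4H-chromen-4-one | COc1cc(-c2cc(=O)c3c(O)c(OC)c(O)c(OC)c3o2)cc(O)c1OC | target

Total step count: 8
Longest linear sequence: 8 steps (1 → 17); 9 and 14 enter as purchased materials.

Steps most likely to fail

Step 7. The alkyne is activated only through the pyranone, so the cycloaddition may be slower than thermal decomposition or polymerization of the furan. The bridge may also open in the other direction and lead to the 2'-phenol. In that case ring B would be brought in preformed, setting out from 8. Claisen–Schmidt condensation with purchased 3-(benzyloxy)-4,5-dimethoxybenzaldehyde (KOH, EtOH, rt) should give the chalcone (E)-1-[4,6-bis(benzyloxy)-2-hydroxy-3,5-dimethoxyphenyl]-3-[3-(benzyloxy)-4,5-dimethoxyphenyl]prop-2-en-1-one F1. Oxidative cyclization (catalytic I2, DMSO, 120 °C) should give 5,7-bis(benzyloxy)-2-[3-(benzyloxy)-4,5-dimethoxyphenyl]-6,8-dimethoxy-4H-chromen-4-one F2. Hydrogenolysis of all three benzyl ethers (H2, Pd/C) rejoins the route at 17.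

Step 6. Methoxide may add to C2 of the pyranone and open ring C, or methanol may add in conjugate fashion to the product enynone. The alkoxide-free alternative sets out from 12. Dibromo-olefination (CBr4, PPh3, CH2Cl2, 0 °C) should give 5,7-bis(benzyloxy)-2-(2,2-dibromoethenyl)-6,8-dimethoxy-4H-chromen-4-one F3. Selective removal of the bromine trans to the chromone (Bu3SnH, catalytic Pd(PPh3)4, a zerovalent palladium complex, PhMe, rt) should give 5,7-bis(benzyloxy)-2-[(Z)-2-bromoethenyl]-6,8-dimethoxy-4H-chromen-4-one F4. Anti elimination of hydrogen bromide with Bu4NF in DMF at rt rejoins the route at 13.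

Step 5. Hydrolysis of the acetal next to the electron-poor pyranone may be incomplete, or the aqueous acid needed may cleave the peri benzyl ether on O5 and leave the aldehyde as its hydrate. The alternative reaches the aldehyde by oxidation instead of hydrolysis and sets out from 8. Claisen condensation with diethyl oxalate (NaOEt, EtOH) should give ethyl 4-[4,6-bis(benzyloxy)-2-hydroxy-3,5-dimethoxyphenyl]-2,4-dioxobutanoate F5, which is not isolated. Cyclization with catalytic HCl in EtOH at reflux should give ethyl 5,7-bis(benzyloxy)-6,8-dimethoxy-4-oxo-4H-chromene-2-carboxylate F6. Chemoselective ester reduction (NaBH4, MeOH/THF, 0 °C) should give 5,7-bis(benzyloxy)-2-(hydroxymethyl)-6,8-dimethoxy-4H-chromen-4-one F7. Oxidation with MnO2 in CH2Cl2 rejoins the route at 12.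

Further compounds
F1 | step 7 | (E)-1-[4,6-bis(benzyloxy)-2-hydroxy-3,5-dimethoxyphenyl]-3-[3-(benzyloxy)-4,5-dimethoxyphenyl]prop-2-en-1-one | O=C(/C=C/c1cc(OC)c(OC)c(OCc2ccccc2)c1)c1c(O)c(OC)c(OCc2ccccc2)c(OC)c1OCc1ccccc1
F2 | step 7 | 5,7-bis(benzyloxy)-2-[3-(benzyloxy)-4,5-dimethoxyphenyl]-6,8-dimethoxy-4H-chromen-4-one | COc1cc(-c2cc(=O)c3c(OCc4ccccc4)c(OC)c(OCc4ccccc4)c(OC)c3o2)cc(OCc2ccccc2)c1OC
F3 | step 6 | 5,7-bis(benzyloxy)-2-(2,2-dibromoethenyl)-6,8-dimethoxy-4H-chromen-4-one | BrC(Br)=Cc1cc(=O)c2c(OCc3ccccc3)c(OC)c(OCc3ccccc3)c(OC)c2o1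
F4 | step 6 | 5,7-bis(benzyloxy)-2-[(Z)-2-bromoethenyl]-6,8-dimethoxy-4H-chromen-4-one | Br/C=C\c1cc(=O)c2c(OCc3ccccc3)c(OC)c(OCc3ccccc3)c(OC)c2o1
F5 | step 5 | ethyl 4-[4,6-bis(benzyloxy)-2-hydroxy-3,5-dimethoxyphenyl]-2,4-dioxobutanoate | CCOC(=O)C(=O)CC(=O)c1c(O)c(OC)c(OCc2ccccc2)c(OC)c1OCc1ccccc1
F6 | step 5 | ethyl 5,7-bis(benzyloxy)-6,8-dimethoxy-4-oxo-4H-chromene-2-carboxylate | CCOC(=O)c1cc(=O)c2c(OCc3ccccc3)c(OC)c(OCc3ccccc3)c(OC)c2o1
F7 | step 5 | 5,7-bis(benzyloxy)-2-(hydroxymethyl)-6,8-dimethoxy-4H-chromen-4-one | OCc1cc(=O)c2c(OCc3ccccc3)c(OC)c(OCc3ccccc3)c(OC)c2o1
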